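**Retrosynthetic overview** (germacrane numbering: C1 furanone C=O, C3 enol-ether carbon, C6 ester carbinol, C8 lactone carbinol, C10 quaternary carbon)
1. Target ⇒ C6–O ester bond: macrocyclic alcohol 21 + (2S,3R)-epoxy acid 24 (from Sharpless epoxidation of tiglyl alcohol).
2. 21 ⇒ C6–C7 bond: intramolecular chromium allylation of a Z-enal by a 3-(bromomethyl)butenolide; this closes the ten-membered carbocycle last and sets C6 and C7.
3. Butenolide ⇒ ring-closing metathesis of an allylic 2-(hydroxymethyl)acrylate; its C8–O bond comes from rhodium-catalysed acyloxylation of a 2-butynyl side chain (sets C8).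
4. Furanone ⇒ key C–O ring closure (O–C3, 5-endo-dig) in a one-flask annulation of a Seebach dioxolanone with an enyne acetylide; C10 comes from (S)-lactic acid.
5. Ring order: furanone, then butenolide, then ten-membered carbocycle (the last closure turns the butenolide into the α-methylene lactone).

Assumption: compounds 7, 13 and 22 are bought as such (each is otherwise one routine step from a bulk chemical); TBS = tert-butyldimethylsilyl.

**Step 1**
Reactants: 1 (S)-lactic acid; 2 pivalaldehyde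
Product: 3 (2S,5S)-2-tert-butyl-5-methyl-1,3-dioxolan-4-one
Conditions: p-TsOH·H2O (cat.), pentane, reflux (Dean–Stark); recrystallise at −78 °C
Reagents that add atoms: none
Why: Acid-catalysed acetalisation (Seebach self-regeneration of stereocentres) favours the cis acetal, which is enriched by crystallisation so that the tert-butyl group stores the lactate configuration.

**Step 2**
Reactants: 3 (2S,5S)-2-tert-butyl-5-methyl-1,3-dioxolan-4-one; 4 1-bromobut-2-yne
Product: 6 (2S,5R)-5-(but-2-yn-1-yl)-2-tert-butyl-5-methyl-1,3-dioxolan-4-one, via lithium enolate 5 (not isolated)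
Conditions: LiN(i-Pr)2, THF, −78 °C; then 4, −78 → −30 °C
Reagents that add atoms: none
Why: Seebach enolate alkylation: the propargylic bromide enters anti to the tert-butyl group, so the quaternary carbon (future C10, R) is formed with retention of the lactate configuration.

**Step 3**
Reactants: 7 (Z)-3-methylpent-2-en-4-yn-1-ol
Product: 8 tert-butyldimethyl{[(Z)-3-methylpent-2-en-4-yn-1-yl]oxy}silane
Conditions: TBSCl, imidazole, CH2Cl2, 0 °C → rt
Reagents that add atoms: tert-butyldimethylsilyl chloride, CC(C)(C)[Si](C)(C)Cl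
Why: Standard silylation of the primary alcohol blocks O6, which would otherwise add to the ynone of step 4 and give a furan; the Z-alkene (future C4=C5) is bought in.

**Step 4**
Reactants: 6 (2S,5R)-5-(but-2-yn-1-yl)-2-tert-butyl-5-methyl-1,3-dioxolan-4-one; 8 tert-butyldimethyl{[(Z)-3-methylpent-2-en-4-yn-1-yl]oxy}silane
Product: 12 (R)-2-(but-2-yn-1-yl)-5-[(Z)-4-(TBSO)but-2-en-2-yl]-2-methylfuran-3(2H)-one, via lithium acetylide 9 (not isolated), via dioxolanolate adduct 10 (not isolated), via ynone alkoxide 11 (not isolated)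
Conditions: 8, n-BuLi, THF, −78 °C; then 6, −78 → 0 °C; then MeOH, 0 °C → rt
Reagents that add atoms: none
Why: Proposed new method: one-flask anionic furanone annulation, in which acetylide 9 adds once to the lactone-type carbonyl of 6 (quaternary α-carbon, no enolisation) to give adduct 10, which on warming unravels with loss of pivalaldehyde to the tertiary alkoxide 11, and this closes by 5-endo-dig oxa-Michael addition onto C3 of the ynone (methanol protonates the vinyl anion and makes the closure irreversible), forming the O–C3 bond and the furanone ring while the C10–O bond is never broken so C10 stays R; closest known reaction type: alkynylation of lactones to ynones followed by base- or gold-mediated cyclisation of α′-hydroxy ynones to 3(2H)-furanones.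

**Step 5**
Reactants: 12 (R)-2-(but-2-yn-1-yl)-5-[(Z)-4-(TBSO)but-2-en-2-yl]-2-methylfuran-3(2H)-one; 13 2-(hydroxymethyl)acrylic acid
Product: 15 (S)-1-{(R)-5-[(Z)-4-(TBSO)but-2-en-2-yl]-2-methyl-3-oxo-2,3-dihydrofuran-2-yl}but-3-en-2-yl 2-(hydroxymethyl)acrylate, via terminal allene 14 (not isolated)
Conditions: [Rh(cod)Cl]2 (3 mol%), (R,R)-DIOP (6 mol%), 13 (2 equiv), ClCH2CH2Cl, 70 °C
Reagents that add atoms: none
Why: Breit-type rhodium-catalysed redox-neutral propargylic C–H acyloxylation: Rh–H walks the methyl alkyne to the terminal allene 14 (the other propargylic CH2 is neopentylic), hydrometalation gives a rhodium π-allyl, and the carboxylate attacks the substituted terminus, forming the C8–O bond with catalyst-controlled configuration (the DIOP antipode is the handle for 8S, to be confirmed by Mosher analysis).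

**Step 6**
Reactants: 15 (S)-1-{(R)-5-[(Z)-4-(TBSO)but-2-en-2-yl]-2-methyl-3-oxo-2,3-dihydrofuran-2-yl}but-3-en-2-yl 2-(hydroxymethyl)acrylate
Product: 16 (S)-5-({(R)-5-[(Z)-4-(TBSO)but-2-en-2-yl]-2-methyl-3-oxo-2,3-dihydrofuran-2-yl}methyl)-3-(hydroxymethyl)furan-2(5H)-one
Conditions: second-generation Grubbs catalyst RuCl2(=CHPh)(PCy3)(H2IMes) (5 mol%), toluene, 80 °C
Reagents that add atoms: none
Why: Ring-closing metathesis of the vinyl group and the acrylate gives the five-membered butenolide (C7=C11), while the conjugated trisubstituted Z-alkene and the furanone alkene do not take part.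

**Step 7**
Reactants: 16 (S)-5-({(R)-5-[(Z)-4-(TBSO)but-2-en-2-yl]-2-methyl-3-oxo-2,3-dihydrofuran-2-yl}methyl)-3-(hydroxymethyl)furan-2(5H)-one
Product: 17 (S)-3-(bromomethyl)-5-({(R)-5-[(Z)-4-(TBSO)but-2-en-2-yl]-2-methyl-3-oxo-2,3-dihydrofuran-2-yl}methyl)furan-2(5H)-one
Conditions: CBr4, PPh3, CH2Cl2, 0 °C
Reagents that add atoms: carbon tetrabromide, BrC(Br)(Br)Br
Why: Appel bromination converts the primary allylic alcohol into the bromide under neutral conditions that leave the silyl ether and both lactone/furanone rings intact.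

**Step 8**
Reactants: 17 (S)-3-(bromomethyl)-5-({(R)-5-[(Z)-4-(TBSO)but-2-en-2-yl]-2-methyl-3-oxo-2,3-dihydrofuran-2-yl}methyl)furan-2(5H)-one
Product: 18 (S)-3-(bromomethyl)-5-({(R)-5-[(Z)-4-hydroxybut-2-en-2-yl]-2-methyl-3-oxo-2,3-dihydrofuran-2-yl}methyl)furan-2(5H)-one
Conditions: aq. HF (48%), MeCN, 0 °C (short contact, used at once)
Reagents that add atoms: none
Why: Acidic fluoride desilylation of a primary TBS ether is fast and amine-free, so the reactive allylic bromide survives.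

**Step 9**
Reactants: 18 (S)-3-(bromomethyl)-5-({(R)-5-[(Z)-4-hydroxybut-2-en-2-yl]-2-methyl-3-oxo-2,3-dihydrofuran-2-yl}methyl)furan-2(5H)-one
Product: 19 (Z)-3-{(R)-5-{[(S)-4-(bromomethyl)-5-oxo-2,5-dihydrofuran-2-yl]methyl}-5-methyl-4-oxo-4,5-dihydrofuran-2-yl}but-2-enal
Conditions: Dess–Martin periodinane, CH2Cl2, 0 °C
Reagents that add atoms: none
Why: Dess–Martin oxidation gives the Z-enal without base, so neither Z→E isomerisation nor attack on the allylic bromide is expected.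

**Step 10**
Reactants: 19 (Z)-3-{(R)-5-{[(S)-4-(bromomethyl)-5-oxo-2,5-dihydrofuran-2-yl]methyl}-5-methyl-4-oxo-4,5-dihydrofuran-2-yl}but-2-enal
Product: 21 (6R,7S,8S,10R)-6-hydroxy-1-oxo-3,10-epoxygermacra-2,4Z,11(13)-trien-12,8-olide, via allylchromium dichloride 20 (not isolated)
Conditions: CrCl2 (8 equiv), THF (2 mM, slow addition), rt; cold aq. NH4Cl
Reagents that add atoms: none
Why: Intramolecular Nozaki–Hiyama allylation: the ring-locked E-type allylchromium 20 (trivalent chromium) adds through its γ-carbon C7 to the aldehyde via a chair transition state, anti to the C9 substituent, which forms C6–C7, sets C6 (R) and C7 (anti to O6, trans to C9) and leaves the trans-fused α-methylene 8,12-lactone (C7 is S in 21 only through a CIP priority change).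

**Step 11**
Reactants: 22 (E)-2-methylbut-2-en-1-ol
Product: 23 [(2R,3R)-2,3-dimethyloxiran-2-yl]methanol
Conditions: Ti(OiPr)4 (5 mol%), D-(−)-diisopropyl tartrate (7 mol%), t-BuOOH, 4 Å MS, CH2Cl2, −20 °C
Reagents that add atoms: tert-butyl hydroperoxide, CC(C)(C)OO
Why: Sharpless asymmetric epoxidation; the D-(−)-tartrate delivers oxygen to the face that gives the (2R,3R)-epoxide, and syn addition to the E-alkene keeps the two methyl groups cis.

**Step 12**
Reactants: 23 [(2R,3R)-2,3-dimethyloxiran-2-yl]methanol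
Product: 24 (2S,3R)-2,3-dimethyloxirane-2-carboxylic acid
Conditions: RuCl3·xH2O (2 mol%), NaIO4, CCl4/MeCN/H2O, 0 °C → rt
Reagents that add atoms: water, O; sodium periodate, [Na+].[O-]I(=O)(=O)=O (stoichiometric oxygen source via RuO4)
Why: Sharpless RuO4 oxidation takes the epoxy alcohol to the epoxy acid without touching the epoxide; the C2 descriptor changes from R to S only by CIP priority.

**Step 13**
Reactants: 21 (6R,7S,8S,10R)-6-hydroxy-1-oxo-3,10-epoxygermacra-2,4Z,11(13)-trien-12,8-olide; 24 (2S,3R)-2,3-dimethyloxirane-2-carboxylic acid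
Product: 26 (6R,7R,8S,10R)-1-oxo-3,10-epoxygermacra-2,4Z,11(13)-trien-12,8-olid-6-yl (2S,3R)-2,3-dimethyloxirane-2-carboxylate (CNP0258430.2), via mixed anhydride 25 (not isolated)
Conditions: 24, 2,4,6-trichlorobenzoyl chloride, Et3N, toluene, rt; then 21, DMAP, rt
Reagents that add atoms: none
Why: Yamaguchi esterification through the mixed anhydride 25 acylates the hindered C6 alcohol faster than O6 can translactonise onto C12, and no stereocentre is touched.

**Compound list**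
1 | (S)-lactic acid | C[C@H](O)C(=O)O | starting material
2 | pivalaldehyde | CC(C)(C)C=O | starting material
3 | (2S,5S)-2-tert-butyl-5-methyl-1,3-dioxolan-4-one | C[C@@H]1O[C@H](C(C)(C)C)OC1=O | intermediate
4 | 1-bromobut-2-yne | CC#CCBr | starting material
5 | lithium (S)-2-tert-butyl-5-methyl-1,3-dioxol-4-olate (enolate of 3) | CC1=C([O-])O[C@@H](C(C)(C)C)O1.[Li+] | intermediate
6 | (2S,5R)-5-(but-2-yn-1-yl)-2-tert-butyl-5-methyl-1,3-dioxolan-4-one | CC#CC[C@@]1(C)O[C@H](C(C)(C)C)OC1=O | intermediate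
7 | (Z)-3-methylpent-2-en-4-yn-1-ol | C#C/C(C)=C\CO | starting material
8 | tert-butyldimethyl{[(Z)-3-methylpent-2-en-4-yn-1-yl]oxy}silane | C#C/C(C)=C\CO[Si](C)(C)C(C)(C)C | intermediate
9 | lithium acetylide of 8 | [Li+].[C-]#C/C(C)=C\CO[Si](C)(C)C(C)(C)C | intermediate
10 | lithium (2S,5R)-5-(but-2-yn-1-yl)-2-tert-butyl-5-methyl-4-[(Z)-3-methyl-5-(TBSO)pent-3-en-1-yn-1-yl]-1,3-dioxolan-4-olate (both C4 epimers) | CC#CC[C@@]1(C)O[C@H](C(C)(C)C)OC1([O-])C#C/C(C)=C\CO[Si](C)(C)C(C)(C)C.[Li+] | intermediate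
11 | lithium alkoxide of (2Z,7R)-1-(TBSO)-7-hydroxy-3,7-dimethylundec-2-ene-4,9-diyn-6-one | CC#CC[C@@](C)([O-])C(=O)C#C/C(C)=C\CO[Si](C)(C)C(C)(C)C.[Li+] | intermediate
12 | (R)-2-(but-2-yn-1-yl)-5-[(Z)-4-(TBSO)but-2-en-2-yl]-2-methylfuran-3(2H)-one | CC#CC[C@@]1(C)OC(=CC1=O)/C(C)=C\CO[Si](C)(C)C(C)(C)C | intermediate
13 | 2-(hydroxymethyl)acrylic acid | C=C(CO)C(=O)O | starting material
14 | (R)-2-(buta-2,3-dien-1-yl)-5-[(Z)-4-(TBSO)but-2-en-2-yl]-2-methylfuran-3(2H)-one | C=C=CC[C@@]1(C)OC(=CC1=O)/C(C)=C\CO[Si](C)(C)C(C)(C)C | intermediate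
15 | (S)-1-{(R)-5-[(Z)-4-(TBSO)but-2-en-2-yl]-2-methyl-3-oxo-2,3-dihydrofuran-2-yl}but-3-en-2-yl 2-(hydroxymethyl)acrylate | C=C[C@H](C[C@@]1(C)OC(=CC1=O)/C(C)=C\CO[Si](C)(C)C(C)(C)C)OC(=O)C(=C)CO | intermediate
16 | (S)-5-({(R)-5-[(Z)-4-(TBSO)but-2-en-2-yl]-2-methyl-3-oxo-2,3-dihydrofuran-2-yl}methyl)-3-(hydroxymethyl)furan-2(5H)-one | OCC1=C[C@H](C[C@@]2(C)OC(=CC2=O)/C(C)=C\CO[Si](C)(C)C(C)(C)C)OC1=O | intermediate
17 | (S)-3-(bromomethyl)-5-({(R)-5-[(Z)-4-(TBSO)but-2-en-2-yl]-2-methyl-3-oxo-2,3-dihydrofuran-2-yl}methyl)furan-2(5H)-one | BrCC1=C[C@H](C[C@@]2(C)OC(=CC2=O)/C(C)=C\CO[Si](C)(C)C(C)(C)C)OC1=O | intermediate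
18 | (S)-3-(bromomethyl)-5-({(R)-5-[(Z)-4-hydroxybut-2-en-2-yl]-2-methyl-3-oxo-2,3-dihydrofuran-2-yl}methyl)furan-2(5H)-one | BrCC1=C[C@H](C[C@@]2(C)OC(=CC2=O)/C(C)=C\CO)OC1=O | intermediate
19 | (Z)-3-{(R)-5-{[(S)-4-(bromomethyl)-5-oxo-2,5-dihydrofuran-2-yl]methyl}-5-methyl-4-oxo-4,5-dihydrofuran-2-yl}but-2-enal | BrCC1=C[C@H](C[C@@]2(C)OC(=CC2=O)/C(C)=C\C=O)OC1=O | intermediate
20 | allylchromium dichloride derived from 19 (CrCl2 in place of Br) | Cl[Cr](Cl)CC1=C[C@H](C[C@@]2(C)OC(=CC2=O)/C(C)=C\C=O)OC1=O | intermediate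
21 | (6R,7S,8S,10R)-6-hydroxy-1-oxo-3,10-epoxygermacra-2,4Z,11(13)-trien-12,8-olide | C=C1C(=O)O[C@H]2C[C@@]3(C)OC(=CC3=O)/C(C)=C\[C@@H](O)[C@H]12 | intermediate
22 | (E)-2-methylbut-2-en-1-ol | C/C=C(\C)CO | starting material
23 | [(2R,3R)-2,3-dimethyloxiran-2-yl]methanol | OC[C@@]1(C)O[C@@H]1C | intermediate
24 | (2S,3R)-2,3-dimethyloxirane-2-carboxylic acid | OC(=O)[C@@]1(C)O[C@@H]1C | intermediate
25 | (2S,3R)-2,3-dimethyloxirane-2-carboxylic 2,4,6-trichlorobenzoic anhydride | O=C(OC(=O)[C@@]1(C)O[C@@H]1C)c1c(Cl)cc(Cl)cc1Cl | intermediate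
26 | (6R,7R,8S,10R)-1-oxo-3,10-epoxygermacra-2,4Z,11(13)-trien-12,8-olid-6-yl (2S,3R)-2,3-dimethyloxirane-2-carboxylate | C=C1C(=O)O[C@H]2C[C@@]3(C)OC(=CC3=O)/C(C)=C\[C@@H](OC(=O)[C@@]3(C)O[C@@H]3C)[C@H]12 | target

**Total step count:** 13. **Longest linear sequence:** 10 steps (1, 2, 4, 5, 6, 7, 8, 9, 10, 13).

**Three steps most likely to fail**

Step 4 (the proposed new annulation). The risks are a second acetylide addition to the ynone once the adduct opens, capture of acetylide by the released pivalaldehyde, and slow ring closure in the absence of a proton source. The fallback uses known chemistry, sets out from 6 and returns at 12. Opening 6 with N,O-dimethylhydroxylamine hydrochloride and i-PrMgCl gives the Weinreb amide (R)-2-hydroxy-N-methoxy-N,2-dimethylhex-4-ynamide F1. Two equivalents of acetylide 9 then give the isolated hydroxy ynone (2Z,7R)-1-(TBSO)-7-hydroxy-3,7-dimethylundec-2-ene-4,9-diyn-6-one F2. Ph3PAuCl/AgOTf (monovalent gold, 5-endo-dig cyclisation of an α′-hydroxy ynone) closes F2 to 12.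

Step 5 (rhodium acyloxylation). The risks are alkyne walking in the wrong direction, a mismatched diastereoselectivity with the C10 centre, and interference by the free hydroxyl of 13. The fallback sets out from 3 and returns at 17. Alkylation of enolate 5 with allyl bromide gives (2S,5R)-5-allyl-2-tert-butyl-5-methyl-1,3-dioxolan-4-one F3. Annulation with 9 as in step 4 gives (R)-2-allyl-5-[(Z)-4-(TBSO)but-2-en-2-yl]-2-methylfuran-3(2H)-one F4. OsO4 (cat.)/NaIO4 cleaves the terminal alkene to 2-{(R)-5-[(Z)-4-(TBSO)but-2-en-2-yl]-2-methyl-3-oxo-2,3-dihydrofuran-2-yl}acetaldehyde F5. Catalytic asymmetric vinylation with Zn(CH=CH2)2 and a chiral amino alcohol ligand gives (R)-5-[(Z)-4-(TBSO)but-2-en-2-yl]-2-[(S)-2-hydroxybut-3-en-1-yl]-2-methylfuran-3(2H)-one F6. Acylation with 2-(bromomethyl)acryloyl chloride and 2,6-di-tert-butyl-4-methylpyridine gives (S)-1-{(R)-5-[(Z)-4-(TBSO)but-2-en-2-yl]-2-methyl-3-oxo-2,3-dihydrofuran-2-yl}but-3-en-2-yl 2-(bromomethyl)acrylate F7. Ring-closing metathesis with second-generation Grubbs catalyst then gives 17 directly.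

Step 10 (macrocyclisation). The risks are reduction or dimerisation of the allylchromium before a strained ring closes, the wrong face at C7 (cis-fused lactone), Z→E drift of the enal, and translactonisation of the chromium alkoxide. The fallback replaces the reductive organometallic closure by an allylboration; it sets out from 17 and returns at 21. Miyaura borylation (Pd2(dba)3, B2pin2, KOAc) gives the allylboronate (S)-5-({(R)-5-[(Z)-4-(TBSO)but-2-en-2-yl]-2-methyl-3-oxo-2,3-dihydrofuran-2-yl}methyl)-3-[(pinacolatoboryl)methyl]furan-2(5H)-one F8. Aqueous HF in MeCN gives the corresponding Z-allylic alcohol F9. Dess–Martin oxidation gives the boronate Z-enal F10. Sc(OTf)3 (cat.) in toluene at high dilution closes F10 through the same closed chair transition state, and aqueous work-up releases 21.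

**Further compounds**
F1 | step 4 | (R)-2-hydroxy-N-methoxy-N,2-dimethylhex-4-ynamide | CC#CC[C@@](C)(O)C(=O)N(C)OC
F2 | step 4 | (2Z,7R)-1-(TBSO)-7-hydroxy-3,7-dimethylundec-2-ene-4,9-diyn-6-one | CC#CC[C@@](C)(O)C(=O)C#C/C(C)=C\CO[Si](C)(C)C(C)(C)C
F3 | step 5 | (2S,5R)-5-allyl-2-tert-butyl-5-methyl-1,3-dioxolan-4-one | C=CC[C@@]1(C)O[C@H](C(C)(C)C)OC1=O
F4 | step 5 | (R)-2-allyl-5-[(Z)-4-(TBSO)but-2-en-2-yl]-2-methylfuran-3(2H)-one | C=CC[C@@]1(C)OC(=CC1=O)/C(C)=C\CO[Si](C)(C)C(C)(C)C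
F5 | step 5 | 2-{(R)-5-[(Z)-4-(TBSO)but-2-en-2-yl]-2-methyl-3-oxo-2,3-dihydrofuran-2-yl}acetaldehyde | O=CC[C@@]1(C)OC(=CC1=O)/C(C)=C\CO[Si](C)(C)C(C)(C)C
F6 | step 5 | (R)-5-[(Z)-4-(TBSO)but-2-en-2-yl]-2-[(S)-2-hydroxybut-3-en-1-yl]-2-methylfuran-3(2H)-one | C=C[C@@H](O)C[C@@]1(C)OC(=CC1=O)/C(C)=C\CO[Si](C)(C)C(C)(C)C
F7 | step 5 | (S)-1-{(R)-5-[(Z)-4-(TBSO)but-2-en-2-yl]-2-methyl-3-oxo-2,3-dihydrofuran-2-yl}but-3-en-2-yl 2-(bromomethyl)acrylate | C=C[C@H](C[C@@]1(C)OC(=CC1=O)/C(C)=C\CO[Si](C)(C)C(C)(C)C)OC(=O)C(=C)CBr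
F8 | step 10 | (S)-5-({(R)-5-[(Z)-4-(TBSO)but-2-en-2-yl]-2-methyl-3-oxo-2,3-dihydrofuran-2-yl}methyl)-3-[(4,4,5,5-tetramethyl-1,3,2-dioxaborolan-2-yl)methyl]furan-2(5H)-one | CC1(C)OB(CC2=C[C@H](C[C@@]3(C)OC(=CC3=O)/C(C)=C\CO[Si](C)(C)C(C)(C)C)OC2=O)OC1(C)C
F9 | step 10 | (S)-5-({(R)-5-[(Z)-4-hydroxybut-2-en-2-yl]-2-methyl-3-oxo-2,3-dihydrofuran-2-yl}methyl)-3-[(4,4,5,5-tetramethyl-1,3,2-dioxaborolan-2-yl)methyl]furan-2(5H)-one | CC1(C)OB(CC2=C[C@H](C[C@@]3(C)OC(=CC3=O)/C(C)=C\CO)OC2=O)OC1(C)C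
F10 | step 10 | (Z)-3-{(R)-5-methyl-4-oxo-5-{[(S)-5-oxo-4-[(4,4,5,5-tetramethyl-1,3,2-dioxaborolan-2-yl)methyl]-2,5-dihydrofuran-2-yl]methyl}-4,5-dihydrofuran-2-yl}but-2-enal | CC1(C)OB(CC2=C[C@H](C[C@@]3(C)OC(=CC3=O)/C(C)=C\C=O)OC2=O)OC1(C)C
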